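**The vessel.** Each closed, stirred flask starts with its acidic substrate wholly solid, and the flasks differ in temperature.

in all of them: solid acidic substrate 0.12 M; free base 2.00 equiv; electrophile 0.900 equiv; time 8.0 min
- dusk: at 25 °C until 1.5 min, from then on at 85 °C
- spring: temperature 55 °C
- midnight: temperature 85 °C
- noon: temperature 25 °C

    electrophile + anion → product (k1 = 336 M⁻¹ min⁻¹, Ea1 = 41.0 kJ mol⁻¹)
    acidic substrate + free base ⇌ protonated base + anion, settled at all times (K2 = 0.417, ΔH2 = −42.0 kJ mol⁻¹)
    solid acidic substrate ⇌ acidic substrate, rate k3*(cs3 - [acidic substrate]) while solid is left; crystals form when [acidic substrate] > cs3 (cs3 = 29 mM, k3 = 2.68 min⁻¹)
    (constants at 25 °C)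

- given per volume of solution although it is solid: solid acidic substrate
- the constants hold at 25 °C; other temperatures follow from the activation energies and enthalpies
- at the start none of the solid acidic substrate is in solution

- the best flask by amount of product, in percent of the solid acidic substrate charged; "all alike" if 1.5 percentage points covers them all (dusk / spring / midnight / noon / all alike)
- amount of product at the end, in percent of the solid acidic substrate charged, dusk
- amount of product at the end, in percent of the solid acidic substrate charged, spring
- amount of product at the end, in percent of the solid acidic substrate charged, midnight
- amount of product at the end, in percent of the solid acidic substrate charged, noon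

**Turned round.** What must be true for these flasks to part by more than 1.5 percentage points? One of them must fail to reach its cap inside the run. Electrophile is the limiting reagent, charged at 0.900 equiv, less than the free base at 2.00 equiv, so I put the cap at 90.0%. To miss it, a flask needs a supply of anion as slow as the run is long.

**Feed time.** With no substrate yet dissolved, dissolving delivers 0.0777 M min⁻¹. At that starting rate, the electrophile's worth of substrate takes 1.39 min. I call this the feed time: charged electrophile divided by dissolution coefficient times solubility. At the full charge of electrophile, an anion meets it in 0.0276 min at 25 °C, much quicker than the feed, so dissolving is the rate-limiting step at the start. The dissolving step carries no activation energy, so the feed time is one number for the flasks. It is shorter than the run of 8.0 min, at 17.4% of it. On this estimate I commit to the cap in each flask.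

**The forecast.** It gives 90% for dusk, 90% for spring, 90% for midnight and 90% for noon, so its verdict is all alike. Its words are “the electrophile is nearly used up in about 2 minutes of the 8 available”. It says about 2 minutes where I reckon 1.39 min; the end is the same.

**The result.** Dusk gives 90.0%, spring 90.0%, midnight 90.0% and noon 90.0%, so the verdict is all alike.

**The cap.** The depletion of electrophile is the main reason midnight stops at 90.0%: without it, midnight reaches 100%. Midnight takes 1.29 min to convert 70.0% of the solid, where the feed time scaled to that share gives 1.08 min. A neighbour of midnight charged with 0.360 equiv of electrophile has a feed time of 0.556 min. After 8.00 min that neighbour holds 36.0% product, 0% of its electrophile and 37.4% of the solid acidic substrate still undissolved.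

The constants used here are invented; the flask was simulated.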